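Which of the four flasks holds the most complex with two exchanged at 6.0 min is a question of how far each climbs with its charge, and two earlier runs at the same held gas level show that climb.

| flask | starting complex | gas | remark | time |
|---|---|---|---|---|
| Saturday's | 0.055 M | 54 mM (held) | run made earlier |  |
| Friday's | 0.32 M | 54 mM (held) | run made earlier |  |
| epsilon | 0.20 M | 54 mM (held) |  | 6.0 min |
| eta | 0.13 M | 54 mM (held) |  | 6.0 min |
| beta | 0.040 M | 54 mM (held) |  | 6.0 min |
| gamma | 0.080 M | 54 mM (held) |  | 6.0 min |

- Saturday's (time / min: complex with two exchanged / %): 0.500: 1.5; 0.833: 7.0; 1.50: 21.5; 3.00: 45.2; 6.00: 59.5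
- Friday's (time / min: complex with two exchanged / %): 0.500: 1.6; 0.833: 4.0; 1.50: 9.3; 3.00: 18.5; 6.00: 23.3

(scatter of a reading: 0.5 percentage points)

- at the start none of the gas is in solution

- the flasks put in order of amount of complex with two exchanged, in percent of the starting complex charged, best first, at 6.0 min (epsilon / eta / beta / gamma)
- the amount of complex with two exchanged, in percent of the starting complex charged of the flask you put first, at 6.0 min
- the amount of complex with two exchanged, in percent of the starting complex charged of the flask you put last, at 6.0 min

Let x be the converted share of a charge c of starting complex. By 0.833 min the readings stand at 7.0% on Saturday and 4.0% on Friday, a ratio of 1.75, while Friday's charge is 5.82 times Saturday's. Two things then slow the climb: the forward rate shrinks with the unconverted share, and the back rate grows with x times the square of the released leaving ligand, two per exchanged complex. Between 3.00 min and 6.00 min, x rises by 0.0160 min⁻¹ on Friday against 0.0477 min⁻¹ on Saturday, slower even though 76.7% of Friday's charge is unconverted against 40.5% of Saturday's, so the back rate is what holds Friday down.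

Dividing back rate by forward rate removes time and leaves c squared times x cubed over the unconverted share, a reaction quotient with the gas held. The last readings give 0.00157 M^2 on Saturday and 0.00169 M^2 on Friday, and their mean is the stall number S, 0.00163 M^2. A flask therefore stands where x cubed over the unconverted share equals S over c squared, which is 1.02 for beta and 0.0408 for epsilon. This reckoning gives 68.5% in beta and 30.5% in epsilon, with the order running against the charge. The forecast has the same order, beta > gamma > eta > epsilon, with 67% for beta, lower than this reckoning, “allowing for slightly slower kinetics”, and 30.5% for epsilon.

The flasks give beta > gamma > eta > epsilon, with 65.5% in beta and 30.8% in epsilon.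

    gas ⇌ incoming ligand, rate k1*(csat - [incoming ligand]) (kL = 0.0530 s⁻¹)
    complex with one exchanged + incoming ligand ⇌ leaving ligand + complex with two exchanged (K = 4.40, k = 0.500 M⁻¹ s⁻¹)
    starting complex + incoming ligand ⇌ leaving ligand + complex with one exchanged (K = 1.60, k = 0.160 M⁻¹ s⁻¹)

Beta's result gives a stall number of 0.00130 M^2, below S, while the flask like beta charged with 0.16 M reaches 35.1%, which gives 0.00171 M^2, close to S. In beta the step from starting complex, both ways together, has a relaxation half-life of 0.710 min at 6.00 min, far shorter than the 6.0 min elapsed. Even so, beta's complex with two exchanged still climbs, to 68.9% at 60.0 min.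

(All runs are calculated for an exercise, and the scatter is random.)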